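(The constants were drawn at random within sensible limits; what happens was integrated by code.)

**The constants.** The constants below hold at 90 °C, which is zeta's own temperature, so zeta needs no scaling and the other flasks do.

    coupling partner + free catalyst → catalyst intermediate A (k1 = 110 L mol⁻¹ min⁻¹, Ea1 = 37.0 kJ mol⁻¹)
    catalyst intermediate A → catalyst intermediate B (k2 = 7.0 min⁻¹, Ea2 = 86.0 kJ mol⁻¹)
    substrate + catalyst intermediate B → catalyst intermediate C (k3 = 360 L mol⁻¹ min⁻¹, Ea3 = 49.0 kJ mol⁻¹)
    catalyst intermediate C → by-product + catalyst intermediate D (k4 = 350 min⁻¹, Ea4 = 73.0 kJ mol⁻¹)
    catalyst intermediate D ⇌ free catalyst + target (K5 = 0.0048 M, k5 = 1.6 min⁻¹, Ea5 = 99.0 kJ mol⁻¹, ΔH5 = −90.0 kJ mol⁻¹)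
    2 substrate → self-condensation product (k6 = 0.13 L mol⁻¹ min⁻¹, Ea6 = 81.0 kJ mol⁻¹)
    (constants at 90 °C)

| flask | substrate | coupling partner | free catalyst | temperature | time |
|---|---|---|---|---|---|
| epsilon | 10 mM | 30.0 mM | 20 µM | 150 °C | 25 h |
| zeta | 10 mM | 30.0 mM | 20 µM | 90 °C | 25 h |
| delta | 10 mM | 30.0 mM | 20 µM | 120 °C | 25 h |
| gamma | 10 mM | 30.0 mM | 20 µM | 60 °C | 25 h |

- a species is counted by the substrate in it: one self-condensation product counts as two
- for a step with 2 of a species take k times the square, and two of it per event
- the constants hold at 90 °C; other temperatures follow from the activation energies and enthalpies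

* which flask leads in amount of target, in percent of the substrate charged ("all alike" within 1.5 percentage points) (epsilon / zeta / delta / gamma / all alike)
* how much target is there at the end, in percent of the substrate charged: epsilon
* how much target is there at the end, in percent of the substrate charged: zeta
* how much target is there at the end, in percent of the substrate charged: delta
* how much target is there at the end, in percent of the substrate charged: gamma

**Cycle time.** In zeta at the charge, the lifetimes of the catalyst at its stations add up to 1.35 min. This is the cycle time: the sum of the inverse pseudo-first-order constants of the steps around the cycle, with the return of target to free catalyst left out.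

**Time allowance.** At that pace zeta's catalyst turns out 22.2 mM of target in 25 h, more than the 10 mM of substrate charged, so by this reckoning time does not stop zeta.

**The race.** I define the race number r as the substrate lost to self-condensation per unit time over the turnover rate, which is the catalyst charge divided by the cycle time. The share of substrate reaching target is the inverse of one plus r. In zeta at the charge r is 1.76, and I hold the share at that moment as my estimated floor for zeta, 36.3%.

**Weak link.** That share belongs to the start of zeta. At [substrate] of 5.00 mM the cycle lengthens to 1.63 min, but r drops to 0.530, lower than at the charge. I let the share at that midway [substrate] stand for the whole run, which gives zeta 65.4%, and this is the number I commit to.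

**Colder, hotter.** From zeta down to gamma the logarithm of the rise in K5 is 2.68, reckoned from 740, the speed-up of step 2 from gamma to epsilon, and from the fall of K5 in epsilon. Each rate constant falls by the exponential of that logarithm times its own activation energy over the size of dH5. Gamma's cycle time becomes 16.0 min, of which 12.0 min is the release of target from catalyst intermediate D. That station takes longer than the others together, so it is the rate-limiting step. Gamma fits 93.8 cycles into 25 h, which makes less target than the substrate charged, so I put gamma at 18.8%.

For epsilon the logarithm of the fall in K5, read from 7.01 × 10⁻⁵ M, is 4.23, and each rate constant rises by the same rule. Epsilon's cycle time is 0.0897 min, and its r at the midway [substrate] is 1.71. With the return of target still left out, I hold the midway share as an estimated ceiling for epsilon, 36.8%, lower than my zeta figure. I put zeta ahead of gamma and of epsilon, and I do not reckon delta.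

**The forecast.** The forecast names zeta, with 22.5% for epsilon, 65% for zeta, 45.5% for delta and 18.2% for gamma. Its grounds: “Hot flasks therefore suffer product inhibition, while self-condensation (high Ea) accelerates.”

**The result.** The simulation gives zeta the lead at 65.3%, with epsilon at 22.3%, delta at 45.3% and gamma at 18.3%. Gamma still holds 59.9% of its substrate at 25.0 h. Gamma's cycle time at the charge is 11.9 times zeta's, yet gamma's r at the midway [substrate] is 0.498, and that makes a midway share of 66.8% for gamma. At 250 h gamma holds 67.7% of target.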